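Everything rests on disconnecting C4–C5, the bond common to ring A and the lactone ring, in a molecule whose quaternary C10 holds C20 and C1 on opposite faces of ring B. This leads back to a prochiral cyclohexadienone carrying an acrylate on the future C20 oxygen and a chloropropyl chain (future C1–C3). In one operation a copper hydride converts the acrylate into a C4 enolate that adds to C5 of one enantiotopic enone arm, closing the lactone ring and setting C10, C5 and the cis lactone fusion. Ring A then closes by alkylation; ring C and the arene follow by reductive allylation, metathesis and a quinone methide cycloaddition.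

Key step: step 5

Remark (locants): names use the numbering of the target. Ring A = C1–C5 and C10; ring B = C5–C10; ring C = C8, C9, C11–C14. C19 is the lactone carbonyl on C4, C20 the OCH2 on C10, C15 the benzylic CH2. β is the face of ring B that carries C20, α the other face.
Remark (structures): dienone 8 and lactone 10 were checked against the target; C10 and C5 of 10 have the target configuration, and C4 of 10 is provisional because it is re-set in step 7.
Remark (ligand): which antipode of DTBM-SEGPHOS gives 10 in step 5 must be established by experiment.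

Step 1
Reactants: 1 methyl benzoate; 2 1-bromo-3-chloropropane
Product: 4 methyl 1-(3-chloropropyl)cyclohexa-2,5-diene-1-carboxylate, via lithium ester dienolate 3 (not isolated)
Conditions: Li, NH3/THF, t-BuOH (1 equiv), −78 °C; isoprene; then 2, −78 → −33 °C
Reagents that add atoms: none
Why: Birch reductive alkylation: the ester-stabilised dienolate 3 formed by two-electron reduction is alkylated at the carbon bearing the ester, bromide being displaced in preference to chloride, so no stereocentre arises.

Step 2
Reactants: 4 methyl 1-(3-chloropropyl)cyclohexa-2,5-diene-1-carboxylate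
Product: 5 [1-(3-chloropropyl)cyclohexa-2,5-dien-1-yl]methanol
Conditions: LiAlH4, Et2O, 0 °C
Reagents that add atoms: none
Why: Hydride reduction of the ester by LiAlH4, which at 0 °C leaves the primary chloride and the skipped diene untouched.

Step 3
Reactants: 5 [1-(3-chloropropyl)cyclohexa-2,5-dien-1-yl]methanol; 6 acryloyl chloride
Product: 7 [1-(3-chloropropyl)cyclohexa-2,5-dien-1-yl]methyl prop-2-enoate
Conditions: Et3N, CH2Cl2, 0 °C
Reagents that add atoms: none
Why: Acylation of the neopentyl-type primary alcohol with an acid chloride and an amine base, done before the oxidation because a free 4-hydroxymethyl dienone would lose formaldehyde and aromatise.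

Step 4
Reactants: 7 [1-(3-chloropropyl)cyclohexa-2,5-dien-1-yl]methyl prop-2-enoate
Product: 8 [1-(3-chloropropyl)-4-oxocyclohexa-2,5-dien-1-yl]methyl prop-2-enoate
Conditions: Rh2(cap)4 (cap = caprolactamate, 1 mol%), t-BuOOH (70% aq., 5 equiv), K2CO3 (0.5 equiv), CH2Cl2, 23 °C
Reagents that add atoms: tert-butyl hydroperoxide, CC(C)(C)OO
Why: Radical bis-allylic C–H oxidation with tert-butyl hydroperoxide under dirhodium catalysis: the doubly allylic CH2 is by far the weakest C–H bond, the quaternary carbon blocks aromatisation so that the cross-conjugated dienone results, and the electron-poor acrylate is not attacked by the electrophilic peroxyl radical.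

Step 5
Reactants: 8 [1-(3-chloropropyl)-4-oxocyclohexa-2,5-dien-1-yl]methyl prop-2-enoate
Product: 10 (4R,4aS,8aS)-8a-(3-chloropropyl)-4-methyl-4a,5-dihydro-1H-isochromene-3,6(4H,8aH)-dione, via silyl dienol ether 9 (not isolated)
Conditions: Cu(OAc)2 (5 mol%), DTBM-SEGPHOS (5.5 mol%, whichever antipode delivers 10), (EtO)2MeSiH (1.2 equiv), toluene, −40 → 0 °C; then 1 M HCl, THF
Reagents that add atoms: none
Why: A ligated copper hydride, made from Cu(OAc)2, the bisphosphine and the silane, delivers hydride to the CH2 end of the acrylate (the carbon that ends up as the methyl group on C4) and gives a copper ester enolate that adds through C4 to C5 of the dienone; the copper dienolate so formed is silylated by the silane, which returns the copper hydride, and 9 is hydrolysed on work-up. The closest known reactions are the copper hydride-catalysed reductive Michael and reductive aldol cyclisations of tethered enoates and the copper-catalysed desymmetrising cyclisations of 4,4-disubstituted cyclohexadienones. The lactone ring closes in a 6-exo-trig mode. C10 becomes stereogenic only through the choice between the two enantiotopic enone arms, which the chiral bisphosphine on copper makes; C5 is fixed by the tether, since the enolate carbon hangs from C20 and can reach C5 only on the C20 side of the ring, which leaves H5 on the α face; C4 follows from the chair-like approach of the enolate and is of no consequence because it is enolised in step 7. The step needs hydrocupration of the acrylate in preference to the dienone and to the product enone, which is secured by the unhindered terminal CH2 of the acrylate against β-carbons that all adjoin quaternary C10, by the small excess of silane and by the low temperature; the primary chloride is inert to copper hydride.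

Step 6
Reactants: 10 cis-fused lactone enone
Product: 11 tert-butyldimethylsilyl dienol ether of 10 (O-silylated at C7; C6=C7 and C8=C9)
Conditions: t-BuMe2SiOTf, Et3N, CH2Cl2, −78 → 0 °C
Reagents that add atoms: tert-butyldimethylsilyl trifluoromethanesulfonate, CC(C)(C)[Si](C)(C)OS(=O)(=O)C(F)(F)F
Why: Soft enolisation and O-silylation of the enone at C6, its only enolisable position because C10 is quaternary, gives the 2-silyloxy diene and so removes the acidic ketone before the strong base of step 7.

Step 7
Reactants: 11 tert-butyldimethylsilyl dienol ether of 10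
Product: 13 7-oxo-Δ8 tricyclic lactone (rings A and B plus lactone ring; 4α-CH3; 5α-H; C19 and C20 β), via ring A-closed silyl dienol ether 12 (not isolated)
Conditions: KN(SiMe3)2, Bu4NI (10 mol%), THF, −78 → 23 °C; then 1 M HCl, THF
Reagents that add atoms: none
Why: Intramolecular C-alkylation of the potassium lactone enolate (6-exo-tet, iodide-assisted), which can reach the chain terminus only from the face of C10 that carries the chain, so that quaternary C4 forms with C19 β and the methyl group α, followed by acid hydrolysis of the silyl dienol ether 12.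

Step 8
Reactants: 13 7-oxo-Δ8 tricyclic lactone
Product: 14 8-iodo-7-oxo-Δ8 tricyclic lactone
Conditions: I2, pyridine, CH2Cl2, 23 °C
Reagents that add atoms: iodine, II
Why: Johnson α-iodination of the enone (pyridine addition, iodination and elimination), a reaction established for cyclohexenones with a quaternary γ-carbon.

Step 9
Reactants: 14 8-iodo-7-oxo-Δ8 tricyclic lactone
Product: 15 8-methyl-7-oxo-Δ8 tricyclic lactone
Conditions: Me4Sn, Pd2(dba)3 (2.5 mol%), AsPh3, CuI, NMP, 60 °C
Reagents that add atoms: tetramethylstannane, C[Sn](C)(C)C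
Why: Stille cross-coupling of the α-iodo enone with tetramethylstannane under neutral conditions that spare the lactone.

Step 10
Reactants: 15 8-methyl-7-oxo-Δ8 tricyclic lactone; 16 4-bromo-2-methylbut-1-ene
Product: 18 7-(trimethylsilyloxy)-Δ7 silyl enol ether with 8-methyl; 9α-(3-methylbut-3-en-1-yl); 9β-H, via Grignard reagent 17 (not isolated)
Conditions: 16, Mg, THF; then 15, CuBr·SMe2 (20 mol%), Me3SiCl, DMPU, THF, −78 → −40 °C; Et3N
Reagents that add atoms: chlorotrimethylsilane, C[Si](C)(C)Cl
Why: Copper-catalysed conjugate addition of Grignard reagent 17 with in situ silylation: the chain enters C9 axially on the α face, anti to C20 (a configuration that is erased in step 11), and the enolate is captured regiospecifically as the C7–C8 silyl enol ether.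

Step 11
Reactants: 18 silyl enol ether
Product: 19 8-methyl-9-(3-methylbut-3-en-1-yl)-7-oxo-Δ8 tricyclic lactone
Conditions: Pd(OAc)2 (1.1 equiv), MeCN/CH2Cl2, 23 °C
Reagents that add atoms: none
Why: Saegusa–Ito oxidation: the palladium enolate at C8 undergoes β-hydride elimination with H9 and restores the enone, now tetrasubstituted, while the remote 1,1-disubstituted alkene is left alone.

Step 12
Reactants: 19 tetrasubstituted enone; 20 allyl bromide
Product: 22 8α-allyl-8β-methyl-9β-(3-methylbut-3-en-1-yl)-7-oxo tricyclic lactone (9α-H), via lithium enolate 21 (not isolated)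
Conditions: Li (2.2 equiv), NH3/THF, t-BuOH (1.0 equiv), −78 °C; isoprene; then 20, −78 → −33 °C
Reagents that add atoms: none
Why: Stork reductive alkylation of the enone: stereoelectronically controlled axial protonation of the C9 carbanion gives H9 α with the chain equatorial (β), and the regiospecific C8 enolate 21 is allylated on the α face, away from the axial C20 on C10, so that the C8 methyl group ends β.

Step 13
Reactants: 22 allylated ketone
Product: 25 8α-allyl-8β-methyl-9β-(3-methylbut-3-en-1-yl) tricyclic lactone (C7 = CH2), via hydrazone 23 (not isolated), via potassium seco carboxylate 24 (not isolated)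
Conditions: N2H4·H2O, diethylene glycol, 130 °C; KOH, 200 °C; then 2 M HCl, 23 °C
Reagents that add atoms: none
Why: Wolff–Kishner reduction in the Huang-Minlon manner removes the C7 oxygen via hydrazone 23, and the hindered lactone, opened by KOH to 24, re-forms on acidification because C19 and C20 are held 1,3-diaxial on ring A.

Step 14
Reactants: 25 deoxygenated diene lactone
Product: 26 8α-[(E)-prop-1-enyl]-8β-methyl-9β-(3-methylbut-3-en-1-yl) tricyclic lactone
Conditions: RuHCl(CO)(PPh3)3 (5 mol%), toluene, 80 °C
Reagents that add atoms: none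
Why: Ruthenium hydride-catalysed olefin isomerisation moves the monosubstituted allyl double bond into the (E)-propenyl position, where quaternary C8 stops further migration, much faster than it touches the 1,1-disubstituted alkene.

Step 15
Reactants: 26 propenyl diene lactone
Product: 27 tetracyclic alkene lactone (ring C closed; C13=C14; 13-CH3; 8β-CH3; 9α-H)
Conditions: second-generation Grubbs catalyst (5 mol%), toluene, 80 °C
Reagents that add atoms: none
Why: Ring-closing olefin metathesis with loss of propene closes six-membered ring C and gives the trisubstituted C13=C14 double bond.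

Step 16
Reactants: 27 tetracyclic alkene lactone; 28 2-hydroxy-5-methoxybenzyl alcohol
Product: 30 cis-fused 6-methoxychroman (aryl O on C13 α; C15 on C14 α; 13β-CH3; 14β-H), via o-quinone methide 29 (not isolated)
Conditions: 28 (3 equiv, in portions), toluene, 170 °C, sealed tube
Reagents that add atoms: none
Why: Inverse-electron-demand hetero-Diels–Alder reaction of the o-quinone methide 29, formed by thermal dehydration of 28, with the trisubstituted alkene: oxygen bonds to the more substituted C13 and CH2 to C14 in a suprafacial addition on the α face, the β face being shielded by the axial methyl group on C8, which sets C13 (O α, methyl β) and C14 (C15 α) together.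

Step 17
Reactants: 30 cis-fused 6-methoxychroman
Product: 32 CNP0148621.1 (target hydroquinone lactone), via hydroxy quinone 31 (not isolated)
Conditions: (NH4)2Ce(NO3)6, MeCN/H2O, 0 °C; then aq. Na2S2O4, EtOAc, 23 °C
Reagents that add atoms: water, O
Why: Oxidative demethylation of the 6-methoxychroman with ring opening (the tocopherol-to-tocopherylquinone type of reaction), in which water adds to the two oxygen-bearing aryl carbons so that the C13–O bond is never broken and C13 keeps its configuration, followed by dithionite reduction of quinone 31 to the hydroquinone.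

Compound list
1 | methyl benzoate | COC(=O)c1ccccc1 | starting material
2 | 1-bromo-3-chloropropane | ClCCCBr | starting material
3 | lithium enolate of methyl cyclohexa-2,5-diene-1-carboxylate | [Li+].COC([O-])=C1C=CCC=C1 | intermediate
4 | methyl 1-(3-chloropropyl)cyclohexa-2,5-diene-1-carboxylate | COC(=O)C1(CCCCl)C=CCC=C1 | intermediate
5 | [1-(3-chloropropyl)cyclohexa-2,5-dien-1-yl]methanol | OCC1(CCCCl)C=CCC=C1 | intermediate
6 | acryloyl chloride | C=CC(=O)Cl | starting material
7 | [1-(3-chloropropyl)cyclohexa-2,5-dien-1-yl]methyl prop-2-enoate | C=CC(=O)OCC1(CCCCl)C=CCC=C1 | intermediate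
8 | [1-(3-chloropropyl)-4-oxocyclohexa-2,5-dien-1-yl]methyl prop-2-enoate, i.e. 4-(acryloyloxymethyl)-4-(3-chloropropyl)cyclohexa-2,5-dienone | C=CC(=O)OCC1(CCCCl)C=CC(=O)C=C1 | intermediate
9 | diethoxy(methyl)silyl dienol ether of 10 (O–Si at C7; C6=C7 and C8=C9; stereocentres as in 10) | CCO[Si](C)(OCC)OC1=C[C@H]2[C@@H](C)C(=O)OC[C@@]2(CCCCl)C=C1 | intermediate
10 | (4R,4aS,8aS)-8a-(3-chloropropyl)-4-methyl-4a,5-dihydro-1H-isochromene-3,6(4H,8aH)-dione (cis-fused lactone enone; C20 β, H5 α) | O=C1C=C[C@]2(CCCCl)COC(=O)[C@H](C)[C@@H]2C1 | intermediate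
11 | tert-butyldimethylsilyl dienol ether of 10 | CC(C)(C)[Si](C)(C)OC1=C[C@H]2[C@@H](C)C(=O)OC[C@@]2(CCCCl)C=C1 | intermediate
12 | ring A-closed tert-butyldimethylsilyl dienol ether (4α-CH3, 5α-H, C19/C20 β) | CC(C)(C)[Si](C)(C)OC1=C[C@H]2[C@@]3(C)C(=O)OC[C@@]2(CCC3)C=C1 | intermediate
13 | 7-oxo-Δ8 tricyclic lactone (ring A, ring B and C19–O–C20 lactone ring; 4α-CH3, 5α-H, C19 and C20 β) | O=C1C=C[C@]2(CCC3)COC(=O)[C@]3(C)[C@@H]2C1 | intermediate
14 | 8-iodo-7-oxo-Δ8 tricyclic lactone | O=C1C(I)=C[C@]2(CCC3)COC(=O)[C@]3(C)[C@@H]2C1 | intermediate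
15 | 8-methyl-7-oxo-Δ8 tricyclic lactone | O=C1C(C)=C[C@]2(CCC3)COC(=O)[C@]3(C)[C@@H]2C1 | intermediate
16 | 4-bromo-2-methylbut-1-ene | C=C(C)CCBr | starting material
17 | (3-methylbut-3-en-1-yl)magnesium bromide | C=C(C)CC[Mg]Br | intermediate
18 | 7-(trimethylsilyloxy)-Δ7 silyl enol ether, 8-methyl, 9α-(3-methylbut-3-en-1-yl), 9β-H | C[Si](C)(C)OC1=C(C)[C@@H](CCC(C)=C)[C@]2(CCC3)COC(=O)[C@]3(C)[C@@H]2C1 | intermediate
19 | 8-methyl-9-(3-methylbut-3-en-1-yl)-7-oxo-Δ8 tricyclic lactone | O=C1C(C)=C(CCC(C)=C)[C@]2(CCC3)COC(=O)[C@]3(C)[C@@H]2C1 | intermediate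
20 | allyl bromide (3-bromoprop-1-ene) | C=CCBr | starting material
21 | lithium Δ7-enolate, 8-methyl, 9β-(3-methylbut-3-en-1-yl), 9α-H | [Li+].[O-]C1=C(C)[C@H](CCC(C)=C)[C@]2(CCC3)COC(=O)[C@]3(C)[C@@H]2C1 | intermediate
22 | 8α-allyl-8β-methyl-9β-(3-methylbut-3-en-1-yl)-7-oxo tricyclic lactone, 9α-H | O=C1[C@@](C)(CC=C)[C@H](CCC(C)=C)[C@]2(CCC3)COC(=O)[C@]3(C)[C@@H]2C1 | intermediate
23 | C7 hydrazone of 22 | NN=C1[C@@](C)(CC=C)[C@H](CCC(C)=C)[C@]2(CCC3)COC(=O)[C@]3(C)[C@@H]2C1 | intermediate
24 | potassium salt of the ring-opened form of 25 (C19 carboxylate, C20 alcohol) | C1[C@@](C)(CC=C)[C@H](CCC(C)=C)[C@@]2(CO)CCC[C@](C)(C(=O)[O-])[C@@H]2C1.[K+] | intermediate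
25 | 8α-allyl-8β-methyl-9β-(3-methylbut-3-en-1-yl) tricyclic lactone (C7 = CH2), 9α-H | C1[C@@](C)(CC=C)[C@H](CCC(C)=C)[C@]2(CCC3)COC(=O)[C@]3(C)[C@@H]2C1 | intermediate
26 | 8α-[(E)-prop-1-enyl]-8β-methyl-9β-(3-methylbut-3-en-1-yl) tricyclic lactone | C1[C@@](C)(/C=C/C)[C@H](CCC(C)=C)[C@]2(CCC3)COC(=O)[C@]3(C)[C@@H]2C1 | intermediate
27 | tetracyclic alkene lactone (rings A, B, C and lactone ring; C13=C14, 13-CH3, 8β-CH3, 9α-H) | C[C@@]12CC[C@@H]3[C@]4(CCC[C@]3(C)C(=O)OC4)[C@H]1CCC(C)=C2 | intermediate
28 | 2-hydroxy-5-methoxybenzyl alcohol | COc1ccc(O)c(CO)c1 | starting material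
29 | 4-methoxy-6-methylidenecyclohexa-2,4-dien-1-one (o-quinone methide) | COC1=CC(=C)C(=O)C=C1 | intermediate
30 | cis-fused 6-methoxychroman (aryl O on C13 α, C15 on C14 α, 13β-CH3, 14β-H) | C[C@@]12CC[C@@H]3[C@]4(CCC[C@]3(C)C(=O)OC4)[C@H]1CC[C@]5(C)Oc6ccc(OC)cc6C[C@H]25 | intermediate
31 | hydroxy quinone (13α-OH, 13β-CH3, 14α-CH2-(1,4-benzoquinon-2-yl), 14β-H) | C[C@@]12CC[C@@H]3[C@]4(CCC[C@]3(C)C(=O)OC4)[C@H]1CC[C@](C)(O)[C@@H]2CC1=CC(=O)C=CC1=O | intermediate
32 | CNP0148621.1 | C[C@@]12CC[C@@H]3[C@]4(CCC[C@]3(C)C(=O)OC4)[C@H]1CC[C@](C)(O)[C@@H]2Cc1cc(O)ccc1O | target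

Total steps: 17. Longest linear sequence: 17 steps (1 → 32).

Steps most likely to fail

Step 5. The copper hydride may reduce a dienone arm directly, the copper ester enolate may be quenched before it cyclises (leaving the propionate), or the ligand may discriminate the two enone arms poorly. The fallback sets out from 5. Esterification with allyl hydrogen methylmalonate (EDC, DMAP) should give allyl [1-(3-chloropropyl)cyclohexa-2,5-dien-1-yl]methyl 2-methylmalonate F1. Bis-allylic oxidation as in step 4 should give the corresponding dienone F2. A bifunctional cinchona thiourea then effects an organocatalytic desymmetrising Michael addition of the malonate methine to one enone arm, a reaction class known for cyclohexadienones with tethered activated carbon nucleophiles, to give the cis-fused C4 allyl ester lactone F3. Deallylation and decarboxylation with Pd(PPh3)4 and HCO2H/Et3N returns the route at 10, possibly accompanied by the C4 epimer of 10 F4, which converges with 10 in step 7.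

Step 16. Self-condensation of the o-quinone methide may outrun its addition to the hindered, non-activated C13=C14 double bond. The fallback sets out from 27. A Sc(OTf)3-catalysed three-component reaction with 2-hydroxy-5-methoxybenzaldehyde and HC(OMe)3 generates a far more electrophilic O-methyl oxocarbenium ion, which alkylates C14 from the α face and is closed by the phenol oxygen at C13 to give the C15-methoxy chroman F5. Ionic hydrogenolysis of the benzylic ether (Et3SiH, CF3CO2H, CH2Cl2, −20 °C) returns the route at 30.

Step 11. β-Hydride elimination may go toward the C8 methyl group and give the exocyclic enone, or stall, because H9 is pseudo-equatorial after the α-face addition of step 10. The fallback sets out from 15 and bypasses steps 10 and 11. Conjugate addition of thiophenol (PhSH, Et3N) should give the 9-(phenylthio) ketone F6. N-Chlorosuccinimide chlorinates α to sulfur and loss of HCl gives the 8-methyl-9-(phenylthio) enone F7. Copper-mediated addition–elimination with Grignard reagent 17 (CuI, THF, −40 °C) expels thiophenolate, restores the enone without an oxidation step, and returns the route at 19.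

Further compounds
F1 | step 5 | allyl [1-(3-chloropropyl)cyclohexa-2,5-dien-1-yl]methyl 2-methylmalonate | C=CCOC(=O)C(C)C(=O)OCC1(CCCCl)C=CCC=C1
F2 | step 5 | allyl [1-(3-chloropropyl)-4-oxocyclohexa-2,5-dien-1-yl]methyl 2-methylmalonate | C=CCOC(=O)C(C)C(=O)OCC1(CCCCl)C=CC(=O)C=C1
F3 | step 5 | allyl (4aR,8aS)-8a-(3-chloropropyl)-4-methyl-3,6-dioxo-4a,5-dihydro-1H-isochromene-4-carboxylate (cis-fused; C4 unassigned) | O=C1C=C[C@]2(CCCCl)COC(=O)C(C)(C(=O)OCC=C)[C@@H]2C1
F4 | step 5 | C4 epimer of 10 | O=C1C=C[C@]2(CCCCl)COC(=O)[C@@H](C)[C@@H]2C1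
F5 | step 16 | C15-methoxy derivative of chroman 30 (C15 unassigned) | C[C@@]12CC[C@@H]3[C@]4(CCC[C@]3(C)C(=O)OC4)[C@H]1CC[C@]5(C)Oc6ccc(OC)cc6C(OC)[C@H]25
F6 | step 11 | 8-methyl-9-(phenylthio)-7-oxo tricyclic lactone (C8 and C9 unassigned) | O=C1C(C)C(Sc4ccccc4)[C@]2(CCC3)COC(=O)[C@]3(C)[C@@H]2C1
F7 | step 11 | 8-methyl-9-(phenylthio)-7-oxo-Δ8 tricyclic lactone | O=C1C(C)=C(Sc4ccccc4)[C@]2(CCC3)COC(=O)[C@]3(C)[C@@H]2C1
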